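## Analysis of the target

The target is a 2,3,4-trisubstituted tetrahydrofuran. Its ring atoms are numbered O1, C2, C3, C4, C5 here, and this numbering is also used in the names of all ring compounds below. C2 carries a 3,4-dimethoxyphenyl group, C3 a hydroxymethyl group, C4 a 3,4,5-trimethoxybenzoyl group, and C5 is an unsubstituted methylene. The three contiguous stereocentres are (2R,3R,4S): aryl and CH2OH are cis, and the aroyl group is trans to the CH2OH group.

C4 is α to an aryl ketone and is epimerisable. Its 3,4-trans arrangement is the more stable one, so it can be left to a late equilibration. The difficult relation is C2/C3. The cis arrangement is the less stable one, and C2 is a benzylic ether on an electron-rich ring that ionises easily under acid. Any route in which C3 becomes a carbonyl α-carbon puts this relation at risk.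

The sensitive groups are the two electron-rich arenes, the acid-labile C2–O1 bond, the enolisable ketone with a β-oxygen (O1 through C5), and the γ-hydroxy ketone. The 3,4-cis epimer of the γ-hydroxy ketone could close to a bicyclic hemiketal.

The plan rests on a 1,3-relation across the ring. C2 bears a donor (the dimethoxyphenyl group), C4 bears a carbonyl acceptor, and the O1–C5 unit between them is one molecule of formaldehyde. Removing that unit and joining C2 to C4 leaves a donor–acceptor cyclopropane made of C2, C3 and C4.

## Retrosynthetic reasoning

**14 ⇒ 13 (O–Si).** The primary hydroxyl of 14 is kept as a bulky silyl ether until the end. In the early compounds this stops the alcohol from lactonising onto the ester that is cis to it. At the ketone stage it stops a cis epimer from being trapped as a cyclic hemiketal. The forward step is a buffered fluoride cleavage that must leave C4 alone.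

**13 ⇒ 12 (configuration at C4).** No bond is cut. C4 is the only acidic stereocentre, and in 13 its aroyl group sits trans to the C3 substituent, which is the thermodynamic arrangement. C4 therefore needs no control earlier, and 12 may be a mixture of C4 epimers that a mild base converges on 13.

**12 ⇒ 9 + 10 (C4 carbonyl–aryl bond).** Cutting between the ketone carbon and the trimethoxyphenyl ring makes the route convergent. It also keeps this second electron-rich arene away from the Lewis acid step. Forward, the aryllithium 11 made from bromide 10 is acylated by the N-methoxy-N-methylamide 9, and the chelated adduct stops the addition at the ketone.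

**9 ⇒ 8 ⇒ 7 (second ester at C4).** Going backwards, the amide becomes the methyl ester 8, and a second ester is added at C4 to give the geminal diester 7. In 7, C4 is not a stereocentre and carries the acceptor pair that the ring-forming step needs. Forward, one ester is removed by dealkoxycarbonylation and the other is converted into the amide.

**7 ⇒ 5 + 6 (O1–C2 and C4–C5).** Both bonds to the O1–C5 unit are cut and C2 is joined to C4. This gives cyclopropane 5 and formaldehyde 6.

- It is the only disconnection that removes the ring and at the same time reduces the C2/C3 problem to alkene geometry. The cis C2/C3 ring comes from a trans cyclopropane by inversion at C2, and the trans cyclopropane comes from an E-alkene.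
- C3 stays at the alcohol oxidation level throughout and is never enolisable.
- C5 has no substituent, so the aldehyde partner is formaldehyde and no stereocentre arises there.
- The forward reaction has to open the C2–C4 bond with an oxygen nucleophile faster than C2 ionises, and then close C4 onto the oxocarbenium carbon.

**5 ⇒ 4 ⇒ 3 (protecting group and oxidation level).** The silyl ether goes back to alcohol 4 and then to aldehyde 3. The aldehyde is the handle that the cyclopropanation leaves on the future C3.

**3 ⇒ 1 + 2 (both cyclopropane bonds to the malonyl carbon).** Cutting the two bonds from the malonyl carbon gives enal 1 and bromomalonate 2. Forward, a chiral secondary amine catalyst runs a conjugate addition and alkylation cascade. This sets the future C2 and C3 in one step, with the absolute configuration controlled by the catalyst and the trans relation by the ring closure.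

## Alternatives that were turned down

**Alternative 1: ring contraction of a cyclic vinyl acetal.**

- Disconnection: the C2–C3 bond is cut. The ring is traced back to the seven-membered vinyl acetal A2, 2-(3,4-dimethoxyphenyl)-5-[1-(3,4,5-trimethoxyphenyl)ethenyl]-4,5-dihydro-1,3-dioxepine. In A2, C2 is the acetal carbon and C3 is the β-carbon of the enol ether.
- Forward key step: a strong Lewis acid at low temperature breaks the acetal C–O bond on the enol ether side. The aldehyde enolate and the aryl-stabilised oxocarbenium ion recombine through carbon. The ring contracts to A1, 2,3-cis-3,4-trans-2-(3,4-dimethoxyphenyl)-4-[1-(3,4,5-trimethoxyphenyl)ethenyl]tetrahydrofuran-3-carbaldehyde.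
- For it: the step forms the hindered C2–C3 bond directly, and kinetic cis selectivity is established for this reaction type. The two later adjustments are simple and orthogonal: hydride reduction of the aldehyde and oxidative cleavage of the 1-arylvinyl group. No oxygen protecting group is needed.
- Against it:
  - In A1, C3 is the α-carbon of an aldehyde and sits in the less stable cis relation to C2. The same Lewis acid can reopen the ring, so drift to the trans compound is built in.
  - The only stereocentre of A2 that carries the absolute configuration is doubly allylic, flanked by the enol ether and the styrene-type alkene. It must be made enantioselectively and must survive the alkene migration that makes the vinyl acetal.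
  - Chirality passes to C2 and C3 through a loose ion pair, by 1,2-induction only.
  - A2 needs more steps than 5, and the oxidative cleavage must spare two electron-rich arenes.
- Comparison: on precedent for the key step this alternative is stronger, because the chosen annulation has not been shown with formaldehyde. The chosen route offers a C3 that is never enolisable, an absolute configuration set by an established catalytic step and relayed stereospecifically, and a shorter sequence.

**Alternative 2: reductive etherification through a cis-fused lactone.**

- Disconnection: O1–C2 and C2–H are cut. The ring is traced back to the keto lactone A4, 4-(3,4-dimethoxybenzoyl)-3-(hydroxymethyl)dihydrofuran-2(3H)-one. In A4, C2 is the ketone carbon, the hydroxyl on C5 is free, and C3 and C4 are tied into a γ-lactone.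
- Forward key step: acid closes the hemiketal and ionises it to a bicyclic oxocarbenium ion. A silane hydride donor attacks the convex face and pushes the aryl group to the concave face. The product is A3, cis-fused 4-(3,4-dimethoxyphenyl)tetrahydro-1H,3H-furo[3,4-c]furan-1-one.
- For it: the bicyclic shape enforces the cis C2/C3 relation. This is a robust and well-precedented form of control, and it does not depend on the configuration of the enolisable centres of A4. On certainty of the C2/C3 outcome it is stronger than the chosen route.
- Against it:
  - A3 has the C4 carbonyl cis to C3, locked in the lactone. It must be opened, the CH2OH reprotected, the aryl group added, C4 epimerised and the hydroxyl freed. This is the same five-step endgame as the chosen route, on top of a longer preparation of A4.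
  - The absolute configuration of A4 rests on centres α to carbonyls: C3 next to the aryl ketone and C4 next to the lactone. Enolisation under the acidic key step converges the relative configuration but can erode the absolute one.
  - The product is an electron-rich benzylic ether exposed to a Lewis acid and a hydride donor, so ionisation at C2 and over-reduction to a ring-opened compound is a risk.
- Comparison: the chosen route is shorter, and its absolute configuration sits on non-enolisable centres. In place of the safer hydride delivery it offers a stereospecific inversion fed by a catalytic asymmetric step.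

**Alternative 3: acetal cyclisation onto a ketone enol silane.**

- Disconnection: C4–C5 is cut. The O1–C5 unit is carried as a methoxymethyl ether on the C2 oxygen of the open-chain compound A6, methyl (Z)-2-[(3,4-dimethoxyphenyl)(methoxymethoxy)methyl]-4-(3,4,5-trimethoxyphenyl)-4-(trimethylsilyloxy)but-3-enoate, with C2 and C3 configured as in the target.
- Forward key step: a silyl triflate ionises the acetal. The enol silane carbon C4 captures the oxocarbenium carbon and gives A5, methyl 2,3-cis-3,4-trans-2-(3,4-dimethoxyphenyl)-4-(3,4,5-trimethoxybenzoyl)tetrahydrofuran-3-carboxylate.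
- For it: the formaldehyde unit is delivered intramolecularly from a stable acetal. No monomeric formaldehyde is handled and none can polymerise. On this point it is stronger than the chosen route. Both aryl groups are in place before the ring closes.
- Against it:
  - C2 and C3 must be set beforehand in an open chain by an aldol reaction with both relative and absolute control. This costs an auxiliary or its equivalent and extra steps.
  - In A6, C3–H is α to an ester and β to the benzylic acetal oxygen. Forming the enol silane at C4 has to avoid enolisation at C3, which would lead to elimination or epimerisation.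
  - The silyl triflate can also cleave the benzylic C2–O bond of the electron-rich acetal.
  - In A5 both C3 and C4 are enolisable and the cis C2/C3 relation is the less stable one, so C4 cannot be corrected safely.
  - The ester must be reduced in the presence of the aryl ketone, which costs protection or a reduce-and-reoxidise detour.
- Comparison: the chosen route keeps C3 at the alcohol level, sets C2 by a stereospecific step and is shorter. The price is an untested aldehyde partner.

Key step: step 4

Remark: formaldehyde (6) is bought as paraformaldehyde and cracked to the monomer directly before step 4. In the cyclopropanes the aryl-bearing carbon, the CH2O-bearing carbon and the malonyl carbon are the future C2, C3 and C4.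

## Route

**Step 1**
Reactants: 1 (E)-3-(3,4-dimethoxyphenyl)prop-2-enal; 2 dimethyl 2-bromomalonate
Product: 3 dimethyl (2S,3R)-2-(3,4-dimethoxyphenyl)-3-formylcyclopropane-1,1-dicarboxylate (aryl and formyl trans)
Conditions: (S)-α,α-diphenylprolinol trimethylsilyl ether (20 mol%), 2,6-lutidine (1.1 equiv), CH2Cl2, 0 °C → rt
Reagents that add atoms: none
Why: Organocatalytic Michael-initiated ring closure (iminium–enamine cascade): in the E-iminium ion of 1 the diphenyl(silyloxy)methyl group of the (S)-catalyst covers the Re face of the β-carbon, the bromomalonate anion adds to the Si face, and the enamine then displaces bromide in a 3-exo-tet closure that places aryl and formyl trans. Both stereocentres are set here: the catalyst fixes the absolute configuration and the ring closure fixes the trans relation.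

**Step 2**
Reactants: 3 dimethyl (2S,3R)-2-(3,4-dimethoxyphenyl)-3-formylcyclopropane-1,1-dicarboxylate
Product: 4 dimethyl (2S,3R)-2-(3,4-dimethoxyphenyl)-3-(hydroxymethyl)cyclopropane-1,1-dicarboxylate
Conditions: NaBH4, MeOH, −20 °C; pH 7 buffer work-up
Reagents that add atoms: none
Why: Chemoselective borohydride reduction of the aldehyde beside two methyl esters, with no stereocentre touched. Low temperature and a neutral work-up should keep the new alcohol from lactonising onto the cis ester, and the crude alcohol is silylated at once.

**Step 3**
Reactants: 4 dimethyl (2S,3R)-2-(3,4-dimethoxyphenyl)-3-(hydroxymethyl)cyclopropane-1,1-dicarboxylate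
Product: 5 dimethyl (2S,3R)-2-(3,4-dimethoxyphenyl)-3-[(triisopropylsilyloxy)methyl]cyclopropane-1,1-dicarboxylate
Conditions: TIPSCl, imidazole, DMF, 0 °C → rt
Reagents that add atoms: triisopropylsilyl chloride, CC(C)[Si](Cl)(C(C)C)C(C)C
Why: Standard silylation of a primary alcohol. The bulky silyl ether rules out lactonisation and should survive the Lewis acid, hot chloride, the Grignard and aryllithium reagents and DBU, until fluoride removes it.

**Step 4**
Reactants: 5 dimethyl (2S,3R)-2-(3,4-dimethoxyphenyl)-3-[(triisopropylsilyloxy)methyl]cyclopropane-1,1-dicarboxylate; 6 formaldehyde (monomer)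
Product: 7 dimethyl (2R,3R)-2-(3,4-dimethoxyphenyl)-3-[(triisopropylsilyloxy)methyl]tetrahydrofuran-4,4-dicarboxylate (aryl and CH2OSi cis)
Conditions: Sn(OTf)2 (10 mol%), 4 Å MS, CH2Cl2, −78 °C; then cold CH2Cl2 solution of monomeric CH2O (5 equiv, from cracked paraformaldehyde) added last, −78 → −30 °C; Et3N quench
Reagents that add atoms: none
Why: Proposed new method: Sn(OTf)2 chelates the two ester carbonyls of 5 and polarises the bond between the aryl-bearing carbon and the malonyl carbon; the oxygen of 6 attacks the benzylic carbon from the side opposite the departing malonate (SN2-like, O1–C2), and the tin malonate enolate then closes onto the O-alkyl oxocarbenium carbon (C4–C5). The closest known reaction type is the stereospecific Lewis acid-catalysed (3+2) annulation of 2-arylcyclopropane-1,1-diesters with aryl, alkenyl and alkyl aldehydes, which runs through an intimate ion pair with inversion at the donor carbon; formaldehyde has not been shown as the partner. The tetrahydrofuran closes in a 5-(enolexo)-endo-trig aldol-type step, a mode that is routine for oxocarbenium acceptors in this reaction class. C2 is set by inversion of the S-configured donor carbon of 5 and C3 is carried over unchanged, so the trans aryl/CH2OSi cyclopropane should give the 2,3-cis ring; C4 (two identical esters) and C5 (CH2) are not stereocentres, so no 2,5-relation has to be controlled. The step needs regioselective cleavage of the donor–acceptor bond, which is secured because the other bond to the malonyl carbon has no donor. It also needs opening ahead of ionisation to a free benzylic cation, for which the low temperature, the mild divalent tin triflate and the excess of the small aldehyde are chosen. Formaldehyde is a weaker oxygen nucleophile than the aldehydes known to react and polymerises on Lewis acids, so it is used as the monomer in excess and meets the cyclopropane only after the catalyst is bound to the diester.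

**Step 5**
Reactants: 7 dimethyl (2R,3R)-2-(3,4-dimethoxyphenyl)-3-[(triisopropylsilyloxy)methyl]tetrahydrofuran-4,4-dicarboxylate
Product: 8 methyl (2R,3R)-2-(3,4-dimethoxyphenyl)-3-[(triisopropylsilyloxy)methyl]tetrahydrofuran-4-carboxylate (both C4 epimers)
Conditions: LiCl, H2O, DMSO, 140 °C
Reagents that add atoms: none
Why: Krapcho dealkoxycarbonylation: chloride demethylates one ester by SN2, the carboxylate loses CO2 and water protonates the ester enolate. The C4 configuration formed here does not matter because it is equilibrated in step 8, and loss of O1 from the enolate would be the reverse of a 5-endo-trig closure and is stereoelectronically poor.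

**Step 6**
Reactants: 8 methyl (2R,3R)-2-(3,4-dimethoxyphenyl)-3-[(triisopropylsilyloxy)methyl]tetrahydrofuran-4-carboxylate (both C4 epimers)
Product: 9 (2R,3R)-N-methoxy-N-methyl-2-(3,4-dimethoxyphenyl)-3-[(triisopropylsilyloxy)methyl]tetrahydrofuran-4-carboxamide (both C4 epimers)
Conditions: MeNH(OMe)·HCl, iPrMgCl, THF, −20 → 0 °C
Reagents that add atoms: N,O-dimethylhydroxylamine hydrochloride, CNOC.Cl
Why: Weinreb amide formation from an ester with the chloromagnesium amide made in the flask. The silyl ether and the benzylic ether are inert, and any enolisation at C4 only shifts the epimer ratio.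

**Step 7**
Reactants: 9 (2R,3R)-N-methoxy-N-methyl-2-(3,4-dimethoxyphenyl)-3-[(triisopropylsilyloxy)methyl]tetrahydrofuran-4-carboxamide (both C4 epimers); 10 5-bromo-1,2,3-trimethoxybenzene
Product: 12 [(2R,3R)-2-(3,4-dimethoxyphenyl)-3-[(triisopropylsilyloxy)methyl]tetrahydrofuran-4-yl](3,4,5-trimethoxyphenyl)methanone (both C4 epimers), via 3,4,5-trimethoxyphenyllithium 11 (not isolated)
Conditions: 10, n-BuLi, THF, −78 °C; then 9, −78 → −40 °C; aq. NH4Cl
Reagents that add atoms: none
Why: Bromine–lithium exchange followed by Weinreb ketone synthesis. The chelated tetrahedral adduct should hold until work-up, so the addition stops at the ketone.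

**Step 8**
Reactants: 12 [(2R,3R)-2-(3,4-dimethoxyphenyl)-3-[(triisopropylsilyloxy)methyl]tetrahydrofuran-4-yl](3,4,5-trimethoxyphenyl)methanone (both C4 epimers)
Product: 13 [(2R,3R,4S)-2-(3,4-dimethoxyphenyl)-3-[(triisopropylsilyloxy)methyl]tetrahydrofuran-4-yl](3,4,5-trimethoxyphenyl)methanone (3,4-trans)
Conditions: DBU, PhMe, 40 °C
Reagents that add atoms: none
Why: Base-mediated epimerisation of the ketone α-carbon under thermodynamic control. C4 is the only acidic stereocentre, and the aroyl group should settle trans to the C3 substituent and away from the crowded cis C2/C3 face. The hydroxyl is still silylated, so a cis epimer cannot be held back as a bicyclic hemiketal.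

**Step 9**
Reactants: 13 [(2R,3R,4S)-2-(3,4-dimethoxyphenyl)-3-[(triisopropylsilyloxy)methyl]tetrahydrofuran-4-yl](3,4,5-trimethoxyphenyl)methanone
Product: 14 [(2R,3R,4S)-2-(3,4-dimethoxyphenyl)-3-(hydroxymethyl)tetrahydrofuran-4-yl](3,4,5-trimethoxyphenyl)methanone, the target; systematic name [(3S,4R,5R)-5-(3,4-dimethoxyphenyl)-4-(hydroxymethyl)oxolan-3-yl](3,4,5-trimethoxyphenyl)methanone
Conditions: TBAF, AcOH, THF, 0 °C → rt
Reagents that add atoms: none
Why: Fluoride cleavage of the silyl ether, buffered with acetic acid so that neither alkoxide nor basic fluoride disturbs C4. The trans γ-hydroxy ketone has no strain-free hemiketal available and should stay open.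

## Compound list

1 | (E)-3-(3,4-dimethoxyphenyl)prop-2-enal | COc1ccc(/C=C/C=O)cc1OC | starting material
2 | dimethyl 2-bromomalonate | COC(=O)C(Br)C(=O)OC | starting material
3 | dimethyl (2S,3R)-2-(3,4-dimethoxyphenyl)-3-formylcyclopropane-1,1-dicarboxylate | COc1ccc([C@@H]2[C@@H](C=O)C2(C(=O)OC)C(=O)OC)cc1OC | intermediate
4 | dimethyl (2S,3R)-2-(3,4-dimethoxyphenyl)-3-(hydroxymethyl)cyclopropane-1,1-dicarboxylate | COc1ccc([C@@H]2[C@@H](CO)C2(C(=O)OC)C(=O)OC)cc1OC | intermediate
5 | dimethyl (2S,3R)-2-(3,4-dimethoxyphenyl)-3-[(triisopropylsilyloxy)methyl]cyclopropane-1,1-dicarboxylate | COc1ccc([C@@H]2[C@@H](CO[Si](C(C)C)(C(C)C)C(C)C)C2(C(=O)OC)C(=O)OC)cc1OC | intermediate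
6 | formaldehyde (monomer, from paraformaldehyde) | C=O | starting material
7 | dimethyl (2R,3R)-2-(3,4-dimethoxyphenyl)-3-[(triisopropylsilyloxy)methyl]tetrahydrofuran-4,4-dicarboxylate | COc1ccc([C@@H]2OCC(C(=O)OC)(C(=O)OC)[C@@H]2CO[Si](C(C)C)(C(C)C)C(C)C)cc1OC | intermediate
8 | methyl (2R,3R)-2-(3,4-dimethoxyphenyl)-3-[(triisopropylsilyloxy)methyl]tetrahydrofuran-4-carboxylate, both C4 epimers | COc1ccc([C@@H]2OCC(C(=O)OC)[C@@H]2CO[Si](C(C)C)(C(C)C)C(C)C)cc1OC | intermediate
9 | (2R,3R)-N-methoxy-N-methyl-2-(3,4-dimethoxyphenyl)-3-[(triisopropylsilyloxy)methyl]tetrahydrofuran-4-carboxamide, both C4 epimers | COc1ccc([C@@H]2OCC(C(=O)N(C)OC)[C@@H]2CO[Si](C(C)C)(C(C)C)C(C)C)cc1OC | intermediate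
10 | 5-bromo-1,2,3-trimethoxybenzene | COc1cc(Br)cc(OC)c1OC | starting material
11 | 3,4,5-trimethoxyphenyllithium | COc1cc([Li])cc(OC)c1OC | intermediate
12 | [(2R,3R)-2-(3,4-dimethoxyphenyl)-3-[(triisopropylsilyloxy)methyl]tetrahydrofuran-4-yl](3,4,5-trimethoxyphenyl)methanone, both C4 epimers | COc1ccc([C@@H]2OCC(C(=O)c3cc(OC)c(OC)c(OC)c3)[C@@H]2CO[Si](C(C)C)(C(C)C)C(C)C)cc1OC | intermediate
13 | [(2R,3R,4S)-2-(3,4-dimethoxyphenyl)-3-[(triisopropylsilyloxy)methyl]tetrahydrofuran-4-yl](3,4,5-trimethoxyphenyl)methanone | COc1ccc([C@@H]2OC[C@@H](C(=O)c3cc(OC)c(OC)c(OC)c3)[C@@H]2CO[Si](C(C)C)(C(C)C)C(C)C)cc1OC | intermediate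
14 | [(2R,3R,4S)-2-(3,4-dimethoxyphenyl)-3-(hydroxymethyl)tetrahydrofuran-4-yl](3,4,5-trimethoxyphenyl)methanone | COc1ccc([C@@H]2OC[C@@H](C(=O)c3cc(OC)c(OC)c(OC)c3)[C@@H]2CO)cc1OC | target

## Step count and least certain steps

Total step count: 9. Longest linear sequence: 9 steps, from 1 to 14. Bromide 10 enters in step 7 through the non-isolated aryllithium 11.

**Step 4 (key step, proposed new method).**

What may go wrong:
- Formaldehyde may polymerise on the Lewis acid faster than the activated cyclopropane captures it.
- Its weakly basic oxygen may attack too slowly. The cyclopropane would then ionise at the benzylic carbon and stereospecificity would be lost, either by trans-to-cis isomerisation of the cyclopropane or by formation of the 2,3-trans ring.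
- A second formaldehyde may be inserted before ring closure.
- The product may reopen at C2 under the Lewis acid and drift to the more stable 2,3-trans isomer.

Fallback by known chemistry, from 5 back to 7:
- Cyclopropane 5 is annulated under the same Sn(OTf)2 catalysis with (E)-cinnamaldehyde, an aldehyde class known to work. This should give dimethyl (2R,3R,5R)-2-(3,4-dimethoxyphenyl)-5-[(E)-2-phenylethenyl]-3-[(triisopropylsilyloxy)methyl]tetrahydrofuran-4,4-dicarboxylate F1, with the 2,5-cis relation that the mechanism prescribes.
- The styryl group is cleaved with catalytic OsO4 and NaIO4 (2,6-lutidine, dioxane–water) to dimethyl (2R,3R,5S)-2-(3,4-dimethoxyphenyl)-5-formyl-3-[(triisopropylsilyloxy)methyl]tetrahydrofuran-4,4-dicarboxylate F2.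
- The formyl group is removed by decarbonylation with stoichiometric RhCl(PPh3)3 in refluxing toluene. The alkylrhodium intermediate at C5 is flanked by O1 and the quaternary C4, has no β-hydrogen, and can only give the C–H bond. The route rejoins at 7.

**Step 5.**

What may go wrong: at 140 °C the ester enolate released on decarboxylation may expel the ring oxygen (β-elimination to a ring-opened α-methylene ester) before it is protonated. Chloride may also attack the silyl ether.

Fallback, from 7 back to 8: one ester of 7 is saponified with one equivalent of KOH in MeOH–THF–water at room temperature. The ester anti to the silyloxymethyl group is the more exposed one, and the product is 2-(3,4-dimethoxyphenyl)-4-(methoxycarbonyl)-3-[(triisopropylsilyloxy)methyl]tetrahydrofuran-4-carboxylic acid F3. Heating this malonic half-acid in xylene at about 130 °C should release CO2 through a cyclic transition state. That gives the neutral ester enol and never a free enolate or a nucleophile, and the route rejoins at 8.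

**Step 7.**

What may go wrong: the aryllithium may act as a base at C4–H instead of adding, mainly on the hindered 3,4-cis epimer. The amide would then be recovered, or the ring oxygen lost from the lithium enolate.

Fallback, from 9 back to 12: amide 9 is reduced with i-Bu2AlH (THF, −78 °C) to (2R,3R)-2-(3,4-dimethoxyphenyl)-3-[(triisopropylsilyloxy)methyl]tetrahydrofuran-4-carbaldehyde F4. This far more electrophilic carbonyl should take up 11 at −78 °C to give the carbinol [(2R,3R)-2-(3,4-dimethoxyphenyl)-3-[(triisopropylsilyloxy)methyl]tetrahydrofuran-4-yl](3,4,5-trimethoxyphenyl)methanol F5 as a mixture of epimers. Oxidation with Dess–Martin periodinane (NaHCO3, CH2Cl2) returns the route to 12.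

**Step 8.**

What may go wrong: equilibration may be incomplete, or the ketone enolate may lose O1 by E1cB ring opening during prolonged exposure to DBU.

Fallback, from 8 back to 13: C4 is corrected one oxidation state earlier. Ester 8 is equilibrated with catalytic NaOMe in MeOH at room temperature, where the enolate is formed only fleetingly in a protic medium. This should give methyl (2R,3R,4S)-2-(3,4-dimethoxyphenyl)-3-[(triisopropylsilyloxy)methyl]tetrahydrofuran-4-carboxylate F6. It is converted under the conditions of step 6 into (2R,3R,4S)-N-methoxy-N-methyl-2-(3,4-dimethoxyphenyl)-3-[(triisopropylsilyloxy)methyl]tetrahydrofuran-4-carboxamide F7. Addition of 11 as in step 7 then gives 13 directly, and step 8 is no longer needed.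

## Further compounds

F1 | step 4 | dimethyl (2R,3R,5R)-2-(3,4-dimethoxyphenyl)-5-[(E)-2-phenylethenyl]-3-[(triisopropylsilyloxy)methyl]tetrahydrofuran-4,4-dicarboxylate | COc1ccc([C@@H]2O[C@H](/C=C/c3ccccc3)C(C(=O)OC)(C(=O)OC)[C@@H]2CO[Si](C(C)C)(C(C)C)C(C)C)cc1OC
F2 | step 4 | dimethyl (2R,3R,5S)-2-(3,4-dimethoxyphenyl)-5-formyl-3-[(triisopropylsilyloxy)methyl]tetrahydrofuran-4,4-dicarboxylate | COc1ccc([C@@H]2O[C@H](C=O)C(C(=O)OC)(C(=O)OC)[C@@H]2CO[Si](C(C)C)(C(C)C)C(C)C)cc1OC
F3 | step 5 | 2-(3,4-dimethoxyphenyl)-4-(methoxycarbonyl)-3-[(triisopropylsilyloxy)methyl]tetrahydrofuran-4-carboxylic acid, acid anti to the silyloxymethyl group | COc1ccc([C@@H]2OC[C@](C(=O)O)(C(=O)OC)[C@@H]2CO[Si](C(C)C)(C(C)C)C(C)C)cc1OC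
F4 | step 7 | (2R,3R)-2-(3,4-dimethoxyphenyl)-3-[(triisopropylsilyloxy)methyl]tetrahydrofuran-4-carbaldehyde, both C4 epimers | COc1ccc([C@@H]2OCC(C=O)[C@@H]2CO[Si](C(C)C)(C(C)C)C(C)C)cc1OC
F5 | step 7 | [(2R,3R)-2-(3,4-dimethoxyphenyl)-3-[(triisopropylsilyloxy)methyl]tetrahydrofuran-4-yl](3,4,5-trimethoxyphenyl)methanol, mixture of epimers | COc1ccc([C@@H]2OCC(C(O)c3cc(OC)c(OC)c(OC)c3)[C@@H]2CO[Si](C(C)C)(C(C)C)C(C)C)cc1OC
F6 | step 8 | methyl (2R,3R,4S)-2-(3,4-dimethoxyphenyl)-3-[(triisopropylsilyloxy)methyl]tetrahydrofuran-4-carboxylate | COc1ccc([C@@H]2OC[C@@H](C(=O)OC)[C@@H]2CO[Si](C(C)C)(C(C)C)C(C)C)cc1OC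
F7 | step 8 | (2R,3R,4S)-N-methoxy-N-methyl-2-(3,4-dimethoxyphenyl)-3-[(triisopropylsilyloxy)methyl]tetrahydrofuran-4-carboxamide | COc1ccc([C@@H]2OC[C@@H](C(=O)N(C)OC)[C@@H]2CO[Si](C(C)C)(C(C)C)C(C)C)cc1OC
A1 | alternative 1 | 2,3-cis-3,4-trans-2-(3,4-dimethoxyphenyl)-4-[1-(3,4,5-trimethoxyphenyl)ethenyl]tetrahydrofuran-3-carbaldehyde | COc1ccc([C@@H]2OC[C@@H](C(=C)c3cc(OC)c(OC)c(OC)c3)[C@@H]2C=O)cc1OC
A2 | alternative 1 | 2-(3,4-dimethoxyphenyl)-5-[1-(3,4,5-trimethoxyphenyl)ethenyl]-4,5-dihydro-1,3-dioxepine, either acetal epimer | COc1ccc(C2OC[C@@H](C(=C)c3cc(OC)c(OC)c(OC)c3)C=CO2)cc1OC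
A3 | alternative 2 | cis-fused 4-(3,4-dimethoxyphenyl)tetrahydro-1H,3H-furo[3,4-c]furan-1-one, aryl on the concave face | COc1ccc([C@@H]2OC[C@@H]3C(=O)OC[C@H]23)cc1OC
A4 | alternative 2 | 4-(3,4-dimethoxybenzoyl)-3-(hydroxymethyl)dihydrofuran-2(3H)-one, either epimer at the lactone α-carbon | COc1ccc(C(=O)[C@H]2COC(=O)C2CO)cc1OC
A5 | alternative 3 | methyl 2,3-cis-3,4-trans-2-(3,4-dimethoxyphenyl)-4-(3,4,5-trimethoxybenzoyl)tetrahydrofuran-3-carboxylate | COc1ccc([C@@H]2OC[C@@H](C(=O)c3cc(OC)c(OC)c(OC)c3)[C@@H]2C(=O)OC)cc1OC
A6 | alternative 3 | methyl (Z)-2-[(3,4-dimethoxyphenyl)(methoxymethoxy)methyl]-4-(3,4,5-trimethoxyphenyl)-4-(trimethylsilyloxy)but-3-enoate | COc1ccc([C@H](OCOC)[C@@H](C(=O)OC)/C=C(\O[Si](C)(C)C)c2cc(OC)c(OC)c(OC)c2)cc1OC
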